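A direct plan would oxidise 1-docosanol A1 to docosanal A2, add the lithium enolate of 2-phenylethyl acetate A3 to give the racemic β-hydroxy ester A4, dehydrate A4 to the enoate A5 and hydrogenate A5.
Its weakest step would be the aldol addition: it puts at C3 a hydroxyl group and a stereocentre that the target lacks, leaves that centre to chance, and relies on a waxy, enolisable, air-sensitive aldehyde.
The sulfonylation–elimination would be the second: a late step that only removes the oxygen just introduced and can give E/Z and β,γ-isomers or attack the ester.
The third would be the redox frame of oxidation at the start and hydrogenation at the end: two steps that add no complexity, the last one run on the most advanced material.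
In sum, four steps and three changes of oxidation level would be spent on one C–C bond.

Plan of the new route
The route would join (Z)-9-tricosene 1, carbon monoxide 2 and 2-phenylethanol 3 to the target 4 in one palladium-catalysed isomerising alkoxycarbonylation. The retrosynthesis cuts the C1–C2 bond and the bond from C1 to the ester oxygen at once.
The feature that allows this: apart from the ester at C1, the acyl part is an unbranched, unfunctionalised C2–C24 chain (23 carbons, no stereocentre) that reads the same from either end. A palladium hydride may therefore enter at any C=C bond and walk to a terminus before CO and the alcohol are taken up.
No ring is formed; the only ring, the benzene ring of the 2-phenylethyl group, is bought intact in 3.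
C1 arrives at the carboxyl oxidation level as CO, so no aldehyde, no C3 hydroxyl group or stereocentre, no elimination and no hydrogenation arise.

Key step: step 1

Remark on the chemistry: (Z)-9-tricosene (muscalure, a commercial insect attractant) is taken as the olefin. Because the catalyst moves the double bond along the chain, any other positional or geometrical isomer of unbranched tricosene would serve equally.

Step 1
Reactants: 1 (Z)-9-tricosene; 2 carbon monoxide; 3 2-phenylethanol
Product: 4 2-phenylethyl tetracosanoate
Conditions: Pd(OAc)2 (1 mol %), 1,2-bis(di-tert-butylphosphinomethyl)benzene (5 mol %), CH3SO3H (20 mol %), CO (30 bar), 3 (8 equiv)/toluene, 90 °C, 40 h, steel autoclave; vent, pass through a short silica pad, precipitate with MeOH at 0 °C, recrystallise from acetone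
Reagents that add atoms: none
Why: A cationic palladium hydride carrying the bulky diphosphine adds to the C9=C10 bond of 1 and, by fast reversible β-hydride elimination and re-insertion, moves along the unbranched chain until palladium is bound to a terminal CH2; CO 2 inserts into this primary Pd–C bond and 3 cleaves the resulting linear acyl, which gives 4 and returns the hydride. The closest known reaction type is the isomerising alkoxycarbonylation of internal long-chain olefins such as methyl oleate or internal octenes to linear esters with the same Pd(OAc)2/diphosphine/sulfonic acid system. No ring is closed and no stereocentre is formed, so the only selectivity needed is terminal against internal carbonylation. The ligand secures it, because all palladium alkyls interconvert while alcoholysis of the unhindered linear acyl is much faster than that of any α-branched acyl (Curtin–Hammett control). The substrate secures the rest: the C23 chain has no branch, ring or second functional group to stop the walk, and both of its ends lead to the same tetracosanoyl group, so position and geometry of the double bond in 1 are without consequence. The step is an addition in which every atom of 1, 2 and 3 ends in 4, and the small share of methyl-branched esters expected should stay in the acetone mother liquor.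

Compound list
1 | (Z)-9-tricosene (muscalure) | CCCCCCCC/C=C\CCCCCCCCCCCCC | starting material
2 | carbon monoxide | [C-]#[O+] | starting material
3 | 2-phenylethanol | OCCc1ccccc1 | starting material
4 | 2-phenylethyl tetracosanoate (achiral) | CCCCCCCCCCCCCCCCCCCCCCCC(=O)OCCc1ccccc1 | target

Total step count: 1
Longest linear sequence: 1

Steps most likely to fail (the route has a single step, so the list has one entry)

Step 1. Three processes could spoil it:
- Carbonylation could take place at internal carbons before palladium has reached a chain end, which would give branched esters that are hard to remove from the waxy product.
- Alcoholysis of the acyl by the dilute, higher-boiling alcohol could be slow, so that the hydride catalyst decays to metallic (zerovalent) palladium before the olefin is consumed.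
- The sulfonic acid could dehydrate or etherify part of the alcohol at 90 °C.

Fallback, from 3 back to 4, by a decarboxylative radical coupling instead of a carbonylation (known chemistry). Compound 3 would be opened onto succinic anhydride (4-(dimethylamino)pyridine 5 mol %, toluene, 80 °C) to give 4-oxo-4-(2-phenylethoxy)butanoic acid F1. F1 (5 equiv) and commercial docosanoic acid (behenic acid, 1 equiv) would then be electrolysed together under mixed Kolbe conditions (KOH, 5 mol % of the total acid, warm MeOH, Pt anode and cathode, 45 °C, constant current). The electrolysis would be stopped while the electrolyte is still weakly acidic, so that no methoxide builds up to exchange the 2-phenylethyl ester. Anodic decarboxylation of both carboxylates and coupling of the n-heneicosyl radical with the 2-(2-phenylethoxycarbonyl)ethyl radical would form the C3–C4 bond of 4 directly at the alkane oxidation level. The excess of the cheap half-ester should channel the fatty acid into the cross product. The carboxylate layer on the anode should shield the remote phenyl ring. The two symmetrical homo-coupling by-products (a long alkane and a diester) differ enough in polarity from 4 to be removed on silica before recrystallisation from acetone.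

Further compounds
F1 | step 1 | 4-oxo-4-(2-phenylethoxy)butanoic acid (mono(2-phenylethyl) succinate) | OC(=O)CCC(=O)OCCc1ccccc1
A1 | direct plan | 1-docosanol | CCCCCCCCCCCCCCCCCCCCCCO
A2 | direct plan | docosanal | CCCCCCCCCCCCCCCCCCCCCC=O
A3 | direct plan | 2-phenylethyl acetate | CC(=O)OCCc1ccccc1
A4 | direct plan | rac-2-phenylethyl 3-hydroxytetracosanoate | CCCCCCCCCCCCCCCCCCCCCC(O)CC(=O)OCCc1ccccc1
A5 | direct plan | 2-phenylethyl (E)-tetracos-2-enoate | CCCCCCCCCCCCCCCCCCCCC/C=C/C(=O)OCCc1ccccc1
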